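The route rests on taking apart ring C, the para-phenylene ring whose C1 carries the ether oxygen to ring B and whose C4 carries the bridge carbon leading to ring D, into a 2-aryloxybuta-1,3-diene and an ethynyl ketone. One intramolecular Diels–Alder reaction forms both new C–C bonds of ring C and, through them, closes the 18-membered macrocycle while ring C is still a flexible cyclohexa-1,4-diene; the cyclophane strain is paid only on later aromatisation. The precursor is an open A–B–D array: ring B bears the butadien-2-yl ether on its meta oxygen, ring D a CH2C(=O)C≡CH arm, and ring A links both through a diaryl ether and a bibenzyl bridge.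

Key step: step 13

Remarks on the chemistry:
- Ring A is the trisubstituted ring with the ether oxygen to ring D and a para OH. Ring B is the catechol-type ring, ring C the para-phenylene ring, ring D the meta-phenylene ring.
- The target has no stereocentre. The stilbene is carried as an E/Z mixture and the two secondary carbinols as racemates, because each of these stereo-elements is erased in the following operation.
- The ring D side chain is carried as a silyl-protected 2-hydroxyethyl group so that no carbonyl, alkyne or OH meets the titanium methylenation. The ynone is unveiled last and kept in solution.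

Step 1
Reactants: 1 3-(benzyloxy)-4-methoxybenzaldehyde (O-benzylisovanillin, commercial)
Product: 2 [3-(benzyloxy)-4-methoxyphenyl]methanol
Conditions: NaBH4, MeOH, 0 °C
Reagents that add atoms: none
Why: Borohydride reduction of an aromatic aldehyde is chemoselective and leaves the benzyl and methyl ethers untouched.

Step 2
Reactants: 2 [3-(benzyloxy)-4-methoxyphenyl]methanol
Product: 3 [3-(benzyloxy)-4-methoxybenzyl]triphenylphosphonium bromide
Conditions: PPh3·HBr, MeCN, reflux
Reagents that add atoms: triphenylphosphine hydrobromide, [Br-].[PH+](c1ccccc1)(c1ccccc1)c1ccccc1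
Why: Direct phosphonium salt formation from an electron-rich benzylic alcohol (acid-promoted activation of the hydroxyl, then substitution by phosphorus) avoids isolating the benzylic bromide, and the benzyl aryl ether tolerates these conditions.

Step 3
Reactants: 4 2-fluoro-5-methoxybenzaldehyde; 5 3-(2-hydroxyethyl)phenol
Product: 6 2-[3-(2-hydroxyethyl)phenoxy]-5-methoxybenzaldehyde
Conditions: K2CO3, DMF, 120 °C
Reagents that add atoms: none
Why: Nucleophilic aromatic substitution (SNAr) in which the phenoxide of 5 displaces the fluoride activated by the ortho formyl group, while the much less acidic primary alcohol stays un-ionised under carbonate and does not compete.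

Step 4
Reactants: 6 2-[3-(2-hydroxyethyl)phenoxy]-5-methoxybenzaldehyde
Product: 7 2-{3-[2-(tert-butyldimethylsilyloxy)ethyl]phenoxy}-5-methoxybenzaldehyde
Conditions: TBSCl, imidazole, CH2Cl2, rt
Reagents that add atoms: tert-butyldimethylsilyl chloride, CC(C)(C)[Si](C)(C)Cl
Why: Imidazole-promoted silylation of the only hydroxyl group masks it, so that later the phenol alone is acylated and the titanium reagent meets no protic group.

Step 5
Reactants: 3 [3-(benzyloxy)-4-methoxybenzyl]triphenylphosphonium bromide; 7 2-{3-[2-(tert-butyldimethylsilyloxy)ethyl]phenoxy}-5-methoxybenzaldehyde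
Product: 9 tert-butyl{2-[3-(2-{2-[3-(benzyloxy)-4-methoxyphenyl]ethenyl}-4-methoxyphenoxy)phenyl]ethoxy}dimethylsilane (stilbene; E/Z mixture expected), via benzylidene phosphorane 8 (not isolated)
Conditions: t-BuOK, THF, 0 °C; then 7, 0 °C → rt
Reagents that add atoms: none
Why: Wittig olefination of an aryl aldehyde with a semi-stabilised benzylidene ylide, whose alkene geometry is irrelevant because the double bond is saturated in the next step.

Step 6
Reactants: 9 stilbene (E/Z mixture)
Product: 11 5-[2-(2-{3-[2-(tert-butyldimethylsilyloxy)ethyl]phenoxy}-5-methoxyphenyl)ethyl]-2-methoxyphenol, via bibenzyl benzyl ether 10 (not isolated)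
Conditions: H2 (1 atm), 10% Pd/C, EtOAc, rt
Reagents that add atoms: none
Why: Heterogeneous catalytic hydrogenation saturates the stilbene and hydrogenolyses the benzyl ether in one operation, whereas the alkyl silyl ether, the diaryl ether and the methyl ethers are inert over Pd/C in ethyl acetate.

Step 7
Reactants: 11 ring B phenol; 12 acryloyl chloride
Product: 13 5-[2-(2-{3-[2-(tert-butyldimethylsilyloxy)ethyl]phenoxy}-5-methoxyphenyl)ethyl]-2-methoxyphenyl prop-2-enoate
Conditions: Et3N, BHT (cat.), CH2Cl2, −20 → 0 °C
Reagents that add atoms: acryloyl chloride (12), C=CC(Cl)=O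
Why: O-Acylation of a phenol with an acid chloride under amine base, run cold with a radical inhibitor so that the aryl acrylate does not polymerise.

Step 8
Reactants: 13 aryl acrylate; 14 Tebbe reagent Cp2Ti(μ-CH2)(μ-Cl)AlMe2
Product: 15 buta-1,3-dien-2-yl ether of phenol 11 (ring B–O–C(=CH2)–CH=CH2; silyl ether retained)
Conditions: Cp2Ti(μ-CH2)(μ-Cl)AlMe2, pyridine (cat.), THF/toluene, −40 → 0 °C; aq. NaOH quench; basic alumina
Reagents that add atoms: Tebbe reagent (14), C[Al-]1(C)C[Ti]([Cl+]1)(C2C=CC=C2)C2C=CC=C2
Why: Tebbe methylenation of an ester carbonyl (the titanium methylidene forms an oxatitanacyclobutane that collapses to the enol ether and Cp2TiO) is established for aryl esters and for conjugated esters, the latter giving 2-oxybuta-1,3-dienes, and the basic work-up protects the acid-labile product.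

Step 9
Reactants: 15 aryloxydiene silyl ether
Product: 16 2-{3-[2-(2-{3-[(buta-1,3-dien-2-yl)oxy]-4-methoxyphenyl}ethyl)-4-methoxyphenoxy]phenyl}ethanol
Conditions: TBAF, THF, 0 °C → rt
Reagents that add atoms: none
Why: Fluoride-induced desilylation proceeds under basic conditions that the enol ether diene tolerates.

Step 10
Reactants: 16 aryloxydiene primary alcohol
Product: 17 {3-[2-(2-{3-[(buta-1,3-dien-2-yl)oxy]-4-methoxyphenyl}ethyl)-4-methoxyphenoxy]phenyl}acetaldehyde
Conditions: Dess–Martin periodinane, pyridine, CH2Cl2, 0 °C → rt; used crude at once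
Reagents that add atoms: none
Why: Dess–Martin oxidation of a primary alcohol stops at the aldehyde, and the pyridine buffer takes up the acetic acid released so that the enol ether is spared.

Step 11
Reactants: 17 arylacetaldehyde; 18 ethynylmagnesium bromide
Product: 19 1-{3-[2-(2-{3-[(buta-1,3-dien-2-yl)oxy]-4-methoxyphenyl}ethyl)-4-methoxyphenoxy]phenyl}but-3-yn-2-ol (racemic)
Conditions: HC≡CMgBr, THF, −78 → −20 °C; pH 7 phosphate buffer
Reagents that add atoms: ethynylmagnesium bromide (18), C#C[Mg]Br
Why: 1,2-Addition of an alkynyl Grignard reagent to an aldehyde at low temperature should outpace enolisation of the arylacetaldehyde; the carbinol centre forms as a racemate and is erased in the next step.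

Step 12
Reactants: 19 propargylic alcohol (racemic)
Product: 20 1-{3-[2-(2-{3-[(buta-1,3-dien-2-yl)oxy]-4-methoxyphenyl}ethyl)-4-methoxyphenoxy]phenyl}but-3-yn-2-one (seco aryloxydiene ynone)
Conditions: activated MnO2, CH2Cl2, rt; filtered through Celite, diluted with toluene, kept in solution
Reagents that add atoms: none
Why: Oxidation of a propargylic alcohol to the alkynyl ketone with activated MnO2 uses a neutral heterogeneous oxidant removed by filtration, so the diene and the new ynone meet neither acid, base nor high concentration.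

Step 13
Reactants: 20 seco aryloxydiene ynone
Product: 21 macrocyclic 1-aryloxy-4-acylcyclohexa-1,4-diene (ring C as cyclohexa-1,4-diene: C1 bears the oxygen to ring B, C4 the C(=O)CH2 unit to ring D; 18-membered ring closed)
Conditions: toluene (1 mM; 20 added by syringe pump), BHT (cat.), 110 °C
Reagents that add atoms: none
Why: Concerted thermal [4+2] cycloaddition of normal electron demand between the 2-aryloxybutadiene and the ethynyl ketone, the macrocyclic intramolecular variant (tether on diene C2) of the familiar Diels–Alder reactions of 2-oxygenated butadienes with alkynones. The six-membered ring closes suprafacially through the bonds C1(diene)–C(alkyne terminus) and C4(diene)–C(acyl-bearing); the 18-membered ring closes through the same two bonds as a 1,4-bridged cyclohexa-1,4-diene, so the 14-atom tether spans a pliable non-aromatic ring and not a bent benzene. No stereocentre is created. Para regiochemistry is required and is secured by the oxygen donor on C2, which puts the largest HOMO coefficient on the adjacent CH2 and pairs it with the LUMO-rich alkyne terminus, while the tether is long enough not to enforce the meta mode typical of short tethers. Ring closure over oligomerisation is secured by pseudo-high dilution, and BHT with base-washed glassware keeps the enol ether diene from radical and acid-induced decay.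

Step 14
Reactants: 21 macrocyclic cyclohexa-1,4-diene
Product: 22 macrocyclic aryl ketone (dihydroptychantol A di-O-methyl ether carrying C=O at the bridge carbon attached to ring C)
Conditions: DDQ, CH2Cl2, 0 °C → rt
Reagents that add atoms: none
Why: Quinone dehydrogenation of a cyclohexa-1,4-diene (hydride abstraction from a doubly allylic CH2 gives an aryloxy-stabilised cation that loses a proton) is far faster than benzylic oxidation of the bibenzyl bridge at this temperature.

Step 15
Reactants: 22 macrocyclic aryl ketone
Product: 24 dihydroptychantol A di-O-methyl ether, via benzylic carbinol 23 (not isolated)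
Conditions: Et3SiH, TFA, CH2Cl2, 0 °C → rt
Reagents that add atoms: none
Why: Ionic hydrogenation, in which the protonated aryl ketone takes hydride from the silane, the carbinol ionises to a cation stabilised by the para aryloxy group and is reduced again to the methylene, with all ethers untouched.

Step 16
Reactants: 24 dihydroptychantol A di-O-methyl ether
Product: 25 dihydroptychantol A
Conditions: BBr3, CH2Cl2, −78 °C → rt; then H2O
Reagents that add atoms: none
Why: Lewis acid-mediated cleavage of aryl methyl ethers with BBr3 (bromide attacks the methyl group of the boron-complexed ether) frees both phenols, and diaryl ethers are not cleaved under these conditions.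

Compound list
1 | 3-(benzyloxy)-4-methoxybenzaldehyde | COc1ccc(C=O)cc1OCc1ccccc1 | starting material
2 | [3-(benzyloxy)-4-methoxyphenyl]methanol | COc1ccc(CO)cc1OCc1ccccc1 | intermediate
3 | [3-(benzyloxy)-4-methoxybenzyl]triphenylphosphonium bromide | COc1ccc(C[P+](c2ccccc2)(c2ccccc2)c2ccccc2)cc1OCc1ccccc1.[Br-] | intermediate
4 | 2-fluoro-5-methoxybenzaldehyde | COc1ccc(F)c(C=O)c1 | starting material
5 | 3-(2-hydroxyethyl)phenol | OCCc1cccc(O)c1 | starting material
6 | 2-[3-(2-hydroxyethyl)phenoxy]-5-methoxybenzaldehyde | COc1ccc(Oc2cccc(CCO)c2)c(C=O)c1 | intermediate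
7 | 2-{3-[2-(tert-butyldimethylsilyloxy)ethyl]phenoxy}-5-methoxybenzaldehyde | COc1ccc(Oc2cccc(CCO[Si](C)(C)C(C)(C)C)c2)c(C=O)c1 | intermediate
8 | [3-(benzyloxy)-4-methoxybenzylidene]triphenylphosphorane (not isolated) | COc1ccc(C=P(c2ccccc2)(c2ccccc2)c2ccccc2)cc1OCc1ccccc1 | intermediate
9 | tert-butyl{2-[3-(2-{2-[3-(benzyloxy)-4-methoxyphenyl]ethenyl}-4-methoxyphenoxy)phenyl]ethoxy}dimethylsilane (E/Z mixture) | COc1ccc(Oc2cccc(CCO[Si](C)(C)C(C)(C)C)c2)c(C=Cc2ccc(OC)c(OCc3ccccc3)c2)c1 | intermediate
10 | bibenzyl benzyl ether, the ethenyl bridge of 9 saturated (not isolated) | COc1ccc(Oc2cccc(CCO[Si](C)(C)C(C)(C)C)c2)c(CCc2ccc(OC)c(OCc3ccccc3)c2)c1 | intermediate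
11 | 5-[2-(2-{3-[2-(tert-butyldimethylsilyloxy)ethyl]phenoxy}-5-methoxyphenyl)ethyl]-2-methoxyphenol | COc1ccc(Oc2cccc(CCO[Si](C)(C)C(C)(C)C)c2)c(CCc2ccc(OC)c(O)c2)c1 | intermediate
12 | acryloyl chloride | C=CC(Cl)=O | starting material
13 | prop-2-enoate ester of phenol 11 | COc1ccc(Oc2cccc(CCO[Si](C)(C)C(C)(C)C)c2)c(CCc2ccc(OC)c(OC(=O)C=C)c2)c1 | intermediate
14 | Tebbe reagent Cp2Ti(μ-CH2)(μ-Cl)AlMe2 | C[Al-]1(C)C[Ti]([Cl+]1)(C2C=CC=C2)C2C=CC=C2 | starting material
15 | buta-1,3-dien-2-yl ether of phenol 11 | COc1ccc(Oc2cccc(CCO[Si](C)(C)C(C)(C)C)c2)c(CCc2ccc(OC)c(OC(=C)C=C)c2)c1 | intermediate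
16 | 2-{3-[2-(2-{3-[(buta-1,3-dien-2-yl)oxy]-4-methoxyphenyl}ethyl)-4-methoxyphenoxy]phenyl}ethanol | COc1ccc(Oc2cccc(CCO)c2)c(CCc2ccc(OC)c(OC(=C)C=C)c2)c1 | intermediate
17 | {3-[2-(2-{3-[(buta-1,3-dien-2-yl)oxy]-4-methoxyphenyl}ethyl)-4-methoxyphenoxy]phenyl}acetaldehyde | COc1ccc(Oc2cccc(CC=O)c2)c(CCc2ccc(OC)c(OC(=C)C=C)c2)c1 | intermediate
18 | ethynylmagnesium bromide | C#C[Mg]Br | starting material
19 | 1-{3-[2-(2-{3-[(buta-1,3-dien-2-yl)oxy]-4-methoxyphenyl}ethyl)-4-methoxyphenoxy]phenyl}but-3-yn-2-ol (racemic) | COc1ccc(Oc2cccc(CC(O)C#C)c2)c(CCc2ccc(OC)c(OC(=C)C=C)c2)c1 | intermediate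
20 | 1-{3-[2-(2-{3-[(buta-1,3-dien-2-yl)oxy]-4-methoxyphenyl}ethyl)-4-methoxyphenoxy]phenyl}but-3-yn-2-one | COc1ccc(Oc2cccc(CC(=O)C#C)c2)c(CCc2ccc(OC)c(OC(=C)C=C)c2)c1 | intermediate
21 | macrocyclic 1-aryloxy-4-acylcyclohexa-1,4-diene | COc1ccc2c(c1)CCc1ccc(OC)c(c1)OC1=CCC(=CC1)C(=O)Cc1cccc(c1)O2 | intermediate
22 | macrocyclic aryl ketone (ring C aromatic, C=O on the bridge carbon at ring C) | COc1ccc2c(c1)CCc1ccc(OC)c(c1)Oc1ccc(cc1)C(=O)Cc1cccc(c1)O2 | intermediate
23 | macrocyclic benzylic carbinol (racemic; not isolated) | COc1ccc2c(c1)CCc1ccc(OC)c(c1)Oc1ccc(cc1)C(O)Cc1cccc(c1)O2 | intermediate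
24 | dihydroptychantol A di-O-methyl ether | COc1ccc2c(c1)CCc1ccc(OC)c(c1)Oc1ccc(cc1)CCc1cccc(c1)O2 | intermediate
25 | dihydroptychantol A | Oc1ccc2c(c1)CCc1ccc(O)c(c1)Oc1ccc(cc1)CCc1cccc(c1)O2 | target

Total step count: 16.
Longest linear sequence: 14 steps (steps 3 to 16, from 4 and 5 to 25); steps 1 and 2 form the side branch that joins at step 5.

Steps most likely to fail

1. Step 13 (macrocyclising Diels–Alder).
   - What may go wrong: bimolecular cycloaddition and oligomerisation may outrun a slow ring closure. The diene or the ynone may decay thermally before they react. Part of the material may close in the meta-bridged sense if the tether overrides the frontier-orbital preference.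
   - Fallback: close the same macrocycle at the CH2–ring C bond by B-alkyl Suzuki–Miyaura coupling. It sets out from phenol 11 and returns at 24.
   - Ullmann etherification of 11 with 1-bromo-4-iodobenzene (CuI, N,N-dimethylglycine, Cs2CO3, dioxane, 90 °C; reaction at iodine) should give the 4-bromophenyl ether F1.
   - TBAF in THF should free the primary alcohol F2.
   - I2, PPh3 and imidazole should convert it into the primary iodide F3, and t-BuOK in THF should eliminate HI to the ring D styrene F4.
   - Hydroboration with 9-BBN-H should give the B-alkyl-9-BBN borane F5 (not isolated). Under Pd(dppf)Cl2, AsPh3 and Cs2CO3 in DMF/THF/H2O at high dilution this should couple with the aryl bromide and deliver 24 directly.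

2. Step 8 (titanium methylenation of the aryl acrylate).
   - What may go wrong: the electron-poor vinyl ester may be consumed by Lewis acid-induced or anionic polymerisation, or by engagement of its C=C bond with the titanium methylidene, before the carbonyl is methylenated. The enol ether may also hydrolyse during isolation.
   - Fallback: methylenate a saturated ester and unveil the vinyl group afterwards. It sets out from phenol 11 and returns at 15.
   - Acylation with 3-chloropropanoyl chloride (pyridine, CH2Cl2, −20 °C) should give the aryl 3-chloropropanoate F6.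
   - Tebbe methylenation of this non-conjugated ester should give the 4-chlorobut-1-en-2-yl aryl ether F7.
   - Dehydrochlorination with t-BuOK in THF (E2 through the allylic hydrogens) should give diene 15.

3. Step 15 (ionic hydrogenation of the macrocyclic ketone).
   - What may go wrong: the benzylic cation may be captured by a neighbouring electron-rich ring across the macrocycle (transannular Friedel–Crafts alkylation), or the reduction may stop at the carbinol stage.
   - Fallback: an anionic deoxygenation that avoids any cation. It sets out from ketone 22 and returns at 24.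
   - Huang–Minlon Wolff–Kishner reduction (N2H4·H2O, KOH, diethylene glycol, 130 °C then 200 °C) should proceed through the hydrazone F8 (not isolated), which loses dinitrogen under base to give the methylene compound 24.

Further compounds
F1 | step 13 | 4-bromophenyl ether of phenol 11 (silyl ether retained) | COc1ccc(Oc2cccc(CCO[Si](C)(C)C(C)(C)C)c2)c(CCc2ccc(OC)c(Oc3ccc(Br)cc3)c2)c1
F2 | step 13 | 2-{3-[2-(2-{3-(4-bromophenoxy)-4-methoxyphenyl}ethyl)-4-methoxyphenoxy]phenyl}ethanol | COc1ccc(Oc2cccc(CCO)c2)c(CCc2ccc(OC)c(Oc3ccc(Br)cc3)c2)c1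
F3 | step 13 | primary iodide from F2 (ring D 2-iodoethyl) | COc1ccc(Oc2cccc(CCI)c2)c(CCc2ccc(OC)c(Oc3ccc(Br)cc3)c2)c1
F4 | step 13 | ring D styrene carrying the ring C bromide | COc1ccc(Oc2cccc(C=C)c2)c(CCc2ccc(OC)c(Oc3ccc(Br)cc3)c2)c1
F5 | step 13 | B-alkyl-9-BBN borane from F4 (not isolated) | COc1ccc(Oc2cccc(CCB3C4CCCC3CCC4)c2)c(CCc2ccc(OC)c(Oc3ccc(Br)cc3)c2)c1
F6 | step 8 | 3-chloropropanoate ester of phenol 11 | COc1ccc(Oc2cccc(CCO[Si](C)(C)C(C)(C)C)c2)c(CCc2ccc(OC)c(OC(=O)CCCl)c2)c1
F7 | step 8 | 4-chlorobut-1-en-2-yl ether of phenol 11 | COc1ccc(Oc2cccc(CCO[Si](C)(C)C(C)(C)C)c2)c(CCc2ccc(OC)c(OC(=C)CCCl)c2)c1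
F8 | step 15 | hydrazone of ketone 22 (not isolated) | COc1ccc2c(c1)CCc1ccc(OC)c(c1)Oc1ccc(cc1)C(=NN)Cc1cccc(c1)O2
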